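**Retrosynthetic overview**
1. The γ-lactone is closed last: the amide oxygen of an open-chain γ-mesyloxy amide displaces the sulfonate with inversion, and the iminium ether is hydrolysed.
2. The cis-oxirane comes from vanadium-catalysed epoxidation of a Z-trisubstituted alkene, directed syn by that same homoallylic OH before it is inverted.
3. The key C(sp2)–C(sp3) bond is made by light-driven nickel coupling of a Z-alkenyl iodide (umbelliferone ether) with a terminal epoxide; the γ-hydroxyl lactonises and pyrrolidine reopens the lactone to the amide.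
4. The epoxide fragment comes from Seebach alkylation of the (R)-lactic acid/pivalaldehyde dioxolanone with (S)-glycidyl triflate; the alkenyl iodide comes from but-2-yn-1-ol and umbelliferone.
5. Ring order: dioxolanone (temporary) → transient lactone → oxirane → γ-lactone.

Assumption: the target is made exactly as encoded, with the cis-(2S,3R)-oxirane (aryloxymethyl and lactonylmethyl on the same face) and the (2S,4S)-lactone (tertiary OH cis to the side chain).

**Step 1**
Reactants: 1 (R)-lactic acid; 2 pivalaldehyde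
Product: 3 (2R,5R)-2-tert-butyl-5-methyl-1,3-dioxolan-4-one (cis)
Conditions: TsOH·H2O (cat.), H2SO4 (cat.), pentane, reflux, Dean–Stark; recrystallise from pentane/Et2O at −78 °C
Reagents that add atoms: none
Why: Acid-catalysed acetalisation (Seebach self-regeneration of stereocentres) leaves the lactic acid centre untouched and forms the acetal centre mainly cis to the methyl group (about 4:1), the cis isomer being purified by crystallisation.

**Step 2**
Reactants: 4 (R)-glycidol
Product: 5 (S)-glycidyl triflate [(2S)-oxiran-2-ylmethyl trifluoromethanesulfonate]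
Conditions: Tf2O, 2,6-lutidine, CH2Cl2, −78 °C; cold aqueous wash, used at once
Reagents that add atoms: triflic anhydride, O=S(=O)(OS(=O)(=O)C(F)(F)F)C(F)(F)F
Why: O-Sulfonylation of a primary alcohol touches no bond at the stereocentre (the descriptor changes from R to S only because of CIP priorities).

**Step 3**
Reactants: 3 (2R,5R)-2-tert-butyl-5-methyl-1,3-dioxolan-4-one; 5 (S)-glycidyl triflate
Product: 7 (2R,5S)-2-tert-butyl-5-methyl-5-{[(2R)-oxiran-2-yl]methyl}-1,3-dioxolan-4-one, via lithium enolate 6 (not isolated)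
Conditions: LiN(iPr)2 (commercial solution, 1.05 equiv), THF, −78 °C; then 5 (1.2 equiv), −78 → −40 °C
Reagents that add atoms: none
Why: Seebach enolate alkylation: the planar enolate is attacked anti to the tert-butyl group, so the new C–C bond replaces the former C–H with retention (5S), and direct SN2 at the CH2–OTf carbon at −78 °C is far faster than epoxide opening, so the glycidyl centre is carried through unchanged.

**Step 4**
Reactants: 8 but-2-yn-1-ol
Product: 10 (2Z)-3-iodobut-2-en-1-ol, via cyclic alkenylaluminate 9 (not isolated)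
Conditions: NaAlH2(OCH2CH2OCH3)2, THF, 0 °C → rt; then I2, −78 → 0 °C; aq. Na2S2O3 work-up
Reagents that add atoms: iodine, II
Why: Hydroxyl-directed trans-hydroalumination of the propargylic alcohol places aluminium on C3 in a five-membered aluminate, and iodinolysis with retention gives the Z-iodide (iodine cis to CH2OH).

**Step 5**
Reactants: 10 (2Z)-3-iodobut-2-en-1-ol; 11 umbelliferone (7-hydroxy-2H-chromen-2-one)
Product: 12 7-{[(2Z)-3-iodobut-2-en-1-yl]oxy}-2H-chromen-2-one
Conditions: PPh3, DIAD, THF, 0 °C → rt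
Reagents that add atoms: none
Why: Mitsunobu etherification of a primary allylic alcohol with an acidic phenol proceeds by SN2 at CH2 and leaves the alkene geometry untouched.

**Step 6**
Reactants: 7 (2R,5S)-2-tert-butyl-5-methyl-5-{[(2R)-oxiran-2-yl]methyl}-1,3-dioxolan-4-one; 12 7-{[(2Z)-3-iodobut-2-en-1-yl]oxy}-2H-chromen-2-one
Product: 16 (2S,4S,6Z)-2,4-dihydroxy-2,6-dimethyl-8-[(2-oxo-2H-chromen-7-yl)oxy]-1-(pyrrolidin-1-yl)oct-6-en-1-one, via iodohydrin 13 (not isolated), via coupled hydroxy dioxolanone 14 (not isolated), via alkenyl lactone 15 (not isolated)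
Conditions: NiBr2·glyme (10 mol %), 4,4'-di-tert-butyl-2,2'-bipyridine (12 mol %), [Ir(ppy)2(dtbbpy)]PF6 (1 mol %), NaI (0.3 equiv), Et3N·HCl (1 equiv), Et3N (4 equiv), DMA, 450 nm LEDs, 25 °C; then pyrrolidine (10 equiv), 45 °C
Reagents that add atoms: pyrrolidine, C1CCNC1
Why: Proposed new method: NaI/Et3NH+ opens the terminal oxirane of 7 at CH2 to iodohydrin 13 without touching the C–O bond at the stereocentre; the photoreduced iridium complex (quenched by Et3N) takes divalent nickel to zerovalent nickel, which inserts into the C–I bond of 12 with retention of the Z geometry; the primary radical released from 13 by iodine-atom abstraction is captured at nickel, and reductive elimination from trivalent nickel forges the C(sp2)–C(sp3) bond of 14; the γ-hydroxyl of 14 then acylates on the dioxolanone (loss of pivalaldehyde) to lactone 15, which pyrrolidine opens to the non-lactonising amide 16 (coupling and lactonisation may occur in either order and converge on 15); the closest known reaction types are nickel/iodide co-catalysed reductive coupling of terminal epoxides with aryl halides through iodohydrins and nickel/photoredox cross-electrophile coupling of alkyl with aryl or alkenyl halides, the untested part being a geometrically defined alkenyl iodide on an epoxide under light-driven nickel catalysis terminated by acyl transfer from a Seebach acetal.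

**Step 7**
Reactants: 16 (2S,4S,6Z)-2,4-dihydroxy-2,6-dimethyl-8-[(2-oxo-2H-chromen-7-yl)oxy]-1-(pyrrolidin-1-yl)oct-6-en-1-one
Product: 17 (2S,4R)-2,4-dihydroxy-2-methyl-5-[(2R,3S)-2-methyl-3-{[(2-oxo-2H-chromen-7-yl)oxy]methyl}oxiran-2-yl]-1-(pyrrolidin-1-yl)pentan-1-one
Conditions: VO(acac)2 (5 mol %), t-BuOOH (anhydrous in decane, 1.5 equiv), CH2Cl2, 0 °C → rt
Reagents that add atoms: tert-butyl hydroperoxide, CC(C)(C)OO
Why: Hydroxyl-directed vanadium epoxidation of a homoallylic alcohol (Sharpless/Mihelich type) goes through a chair-like vanadate ester in which the carbinol substituent is equatorial and the Z-substituent (1,3-allylic strain) fixes the alkene rotamer, so oxygen is delivered syn to the C4 hydroxyl and both oxirane centres are set from the glycidol-derived carbinol (the C4 descriptor changes from S to R by CIP priority only).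

**Step 8**
Reactants: 17 (2S,4R)-2,4-dihydroxy-2-methyl-5-[(2R,3S)-2-methyl-3-{[(2-oxo-2H-chromen-7-yl)oxy]methyl}oxiran-2-yl]-1-(pyrrolidin-1-yl)pentan-1-one
Product: 20 7-{[(2S,3R)-3-{[(2S,4S)-4-hydroxy-4-methyl-5-oxooxolan-2-yl]methyl}-3-methyloxiran-2-yl]methoxy}-2H-chromen-2-one, via secondary mesylate 18 (not isolated), via iminium lactone 19 (not isolated)
Conditions: MsCl (1.2 equiv), Et3N (2 equiv), CH2Cl2, −20 °C → rt; then THF/aq. NaOAc–AcOH buffer (pH 5), rt
Reagents that add atoms: water, O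
Why: Selective mesylation of the secondary alcohol is followed by neighbouring-group participation of the tertiary amide oxygen (5-exo-tet SN2, inversion at the carbinol carbon) to a cyclic iminium ether whose buffered hydrolysis expels pyrrolidine, giving the γ-lactone with the (S) carbinol centre while the tertiary OH and the oxirane are untouched.

**Compound list**
1 | (R)-lactic acid | C[C@@H](O)C(=O)O | starting material
2 | pivalaldehyde | CC(C)(C)C=O | starting material
3 | (2R,5R)-2-tert-butyl-5-methyl-1,3-dioxolan-4-one | C[C@H]1O[C@@H](C(C)(C)C)OC1=O | intermediate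
4 | (R)-glycidol | OC[C@@H]1CO1 | starting material
5 | (S)-glycidyl triflate | O=S(=O)(OC[C@@H]1CO1)C(F)(F)F | intermediate
6 | lithium (2R)-2-tert-butyl-5-methyl-1,3-dioxol-4-olate (enolate of 3) | [Li+].CC1=C([O-])O[C@H](C(C)(C)C)O1 | intermediate
7 | (2R,5S)-2-tert-butyl-5-methyl-5-{[(2R)-oxiran-2-yl]methyl}-1,3-dioxolan-4-one | C[C@@]1(C[C@@H]2CO2)O[C@@H](C(C)(C)C)OC1=O | intermediate
8 | but-2-yn-1-ol | CC#CCO | starting material
9 | sodium 2,2-bis(2-methoxyethoxy)-3-methyl-2,5-dihydro-1,2-oxaaluminol-2-uide | [Na+].CC1=CCO[Al-]1(OCCOC)OCCOC | intermediate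
10 | (2Z)-3-iodobut-2-en-1-ol | C/C(I)=C/CO | intermediate
11 | umbelliferone | Oc1ccc2ccc(=O)oc2c1 | starting material
12 | 7-{[(2Z)-3-iodobut-2-en-1-yl]oxy}-2H-chromen-2-one | C/C(I)=C/COc1ccc2ccc(=O)oc2c1 | intermediate
13 | (2R,5S)-2-tert-butyl-5-[(2R)-2-hydroxy-3-iodopropyl]-5-methyl-1,3-dioxolan-4-one | C[C@@]1(C[C@@H](O)CI)O[C@@H](C(C)(C)C)OC1=O | intermediate
14 | (2R,5S)-2-tert-butyl-5-{(2S,4Z)-2-hydroxy-4-methyl-6-[(2-oxo-2H-chromen-7-yl)oxy]hex-4-en-1-yl}-5-methyl-1,3-dioxolan-4-one | C[C@@]1(C[C@@H](O)C/C(C)=C\COc2ccc3ccc(=O)oc3c2)O[C@@H](C(C)(C)C)OC1=O | intermediate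
15 | (3S,5S)-3-hydroxy-3-methyl-5-{(2Z)-2-methyl-4-[(2-oxo-2H-chromen-7-yl)oxy]but-2-en-1-yl}oxolan-2-one | C[C@]1(O)C[C@H](C/C(C)=C\COc2ccc3ccc(=O)oc3c2)OC1=O | intermediate
16 | (2S,4S,6Z)-2,4-dihydroxy-2,6-dimethyl-8-[(2-oxo-2H-chromen-7-yl)oxy]-1-(pyrrolidin-1-yl)oct-6-en-1-one | C[C@](O)(C[C@@H](O)C/C(C)=C\COc1ccc2ccc(=O)oc2c1)C(=O)N1CCCC1 | intermediate
17 | (2S,4R)-2,4-dihydroxy-2-methyl-5-[(2R,3S)-2-methyl-3-{[(2-oxo-2H-chromen-7-yl)oxy]methyl}oxiran-2-yl]-1-(pyrrolidin-1-yl)pentan-1-one | C[C@](O)(C[C@@H](O)C[C@@]1(C)O[C@H]1COc1ccc2ccc(=O)oc2c1)C(=O)N1CCCC1 | intermediate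
18 | (2R,4S)-4-hydroxy-4-methyl-1-[(2R,3S)-2-methyl-3-{[(2-oxo-2H-chromen-7-yl)oxy]methyl}oxiran-2-yl]-5-oxo-5-(pyrrolidin-1-yl)pentan-2-yl methanesulfonate | C[C@](O)(C[C@@H](OS(C)(=O)=O)C[C@@]1(C)O[C@H]1COc1ccc2ccc(=O)oc2c1)C(=O)N1CCCC1 | intermediate
19 | 1-[(3S,5S)-3-hydroxy-3-methyl-5-{[(2R,3S)-2-methyl-3-{[(2-oxo-2H-chromen-7-yl)oxy]methyl}oxiran-2-yl]methyl}oxolan-2-ylidene]pyrrolidin-1-ium methanesulfonate | C[C@]1(O)C[C@@H](C[C@@]2(C)O[C@H]2COc2ccc3ccc(=O)oc3c2)OC1=[N+]4CCCC4.CS(=O)(=O)[O-] | intermediate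
20 | 7-{[(2S,3R)-3-{[(2S,4S)-4-hydroxy-4-methyl-5-oxooxolan-2-yl]methyl}-3-methyloxiran-2-yl]methoxy}-2H-chromen-2-one | C[C@]1(O)C[C@@H](C[C@@]2(C)O[C@H]2COc2ccc3ccc(=O)oc3c2)OC1=O | target

**Step count and risks**
Total steps: 8. Longest linear sequence: 5 (steps 1 → 3 → 6 → 7 → 8; the branches 2 → 3 and 4 → 5 → 6 are no longer).

Steps most likely to fail:

Step 6 (the proposed new coupling). The risks are quaternisation or reduction of the transient iodohydrin, loss of Z geometry at nickel, and slow aminolysis. [Ir(ppy)2(dtbbpy)]PF6 was chosen because its triplet energy (about 49 kcal/mol) lies well below that of the 7-alkoxycoumarin (about 62 kcal/mol), so sensitised coumarin dimerisation is not expected. The fallback uses known polar chemistry and sets out from 10 and 7. Alcohol 10 is silylated (TBSCl, imidazole, DMF) to tert-butyl{[(2Z)-3-iodobut-2-en-1-yl]oxy}dimethylsilane F1. Iodine–magnesium exchange (i-PrMgCl·LiCl, THF, −20 °C) gives [(2Z)-4-{[tert-butyl(dimethyl)silyl]oxy}but-2-en-2-yl]magnesium chloride F2 with retention of geometry. F2 opens epoxide 7 at its CH2 terminus under CuI catalysis (10 mol %, −40 → 0 °C), and the magnesium alkoxide lactonises with loss of pivalaldehyde to (3S,5S)-5-[(2Z)-4-{[tert-butyl(dimethyl)silyl]oxy}-2-methylbut-2-en-1-yl]-3-hydroxy-3-methyloxolan-2-one F3. Desilylation (Bu4NF/AcOH, THF) gives (3S,5S)-3-hydroxy-5-[(2Z)-4-hydroxy-2-methylbut-2-en-1-yl]-3-methyloxolan-2-one F4. A Mitsunobu reaction with 11 (PPh3, DIAD) then comes back to the route at 15, which is opened to 16 with pyrrolidine as in the second stage of step 6.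

Step 7 (stereodetermining epoxidation). The risks are an insufficient syn:anti ratio, relactonisation of the γ-hydroxy amide at pentavalent vanadium, and attack of the tertiary hydroxyl on the new oxirane. The fallback is iodocarbonate cyclisation, which also delivers the syn relationship, and sets out from 16. The secondary alcohol is acylated (Boc2O, DMAP cat., MeCN, 0 °C) to tert-butyl (2Z,5S,7S)-7-hydroxy-3,7-dimethyl-8-oxo-1-[(2-oxo-2H-chromen-7-yl)oxy]-8-(pyrrolidin-1-yl)oct-2-en-5-yl carbonate F5. IBr (toluene/CH2Cl2, −80 °C) closes the six-membered carbonate on the tertiary alkene carbon, syn to the carbinol substituent, with anti addition of iodine, giving (2S)-2-hydroxy-3-[(4R,6R)-4-{(1R)-1-iodo-2-[(2-oxo-2H-chromen-7-yl)oxy]ethyl}-4-methyl-2-oxo-1,3-dioxan-6-yl]-2-methyl-1-(pyrrolidin-1-yl)propan-1-one F6. K2CO3 in MeOH cleaves the carbonate, and the tertiary alkoxide displaces iodide with inversion, returning to the route at 17.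

Step 8 (invertive lactonisation). The risks are elimination of the mesylate, hydrolysis of iminium ether 19 toward the hydroxy amide instead of the lactone, and acid sensitivity of the oxirane at pH 5. The fallback separates inversion from ring closure and sets out from 17. An intermolecular Mitsunobu reaction (4-nitrobenzoic acid, PPh3, DIAD, THF) gives the inverted ester (2S,4S)-4-hydroxy-4-methyl-1-[(2R,3S)-2-methyl-3-{[(2-oxo-2H-chromen-7-yl)oxy]methyl}oxiran-2-yl]-5-oxo-5-(pyrrolidin-1-yl)pentan-2-yl 4-nitrobenzoate F7. Brief methanolysis (K2CO3, MeOH, 0 °C) gives (2S,4S)-2,4-dihydroxy-2-methyl-5-[(2R,3S)-2-methyl-3-{[(2-oxo-2H-chromen-7-yl)oxy]methyl}oxiran-2-yl]-1-(pyrrolidin-1-yl)pentan-1-one F8. F8 is lactonised with retention under mild acid (pyridinium p-toluenesulfonate cat., toluene, 50 °C) with loss of pyrrolidine, arriving at 20.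

**Further compounds**
F1 | step 6 | tert-butyl{[(2Z)-3-iodobut-2-en-1-yl]oxy}dimethylsilane | C/C(I)=C/CO[Si](C)(C)C(C)(C)C
F2 | step 6 | [(2Z)-4-{[tert-butyl(dimethyl)silyl]oxy}but-2-en-2-yl]magnesium chloride | C/C([Mg]Cl)=C/CO[Si](C)(C)C(C)(C)C
F3 | step 6 | (3S,5S)-5-[(2Z)-4-{[tert-butyl(dimethyl)silyl]oxy}-2-methylbut-2-en-1-yl]-3-hydroxy-3-methyloxolan-2-one | C[C@]1(O)C[C@H](C/C(C)=C\CO[Si](C)(C)C(C)(C)C)OC1=O
F4 | step 6 | (3S,5S)-3-hydroxy-5-[(2Z)-4-hydroxy-2-methylbut-2-en-1-yl]-3-methyloxolan-2-one | C[C@]1(O)C[C@H](C/C(C)=C\CO)OC1=O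
F5 | step 7 | tert-butyl (2Z,5S,7S)-7-hydroxy-3,7-dimethyl-8-oxo-1-[(2-oxo-2H-chromen-7-yl)oxy]-8-(pyrrolidin-1-yl)oct-2-en-5-yl carbonate | C[C@](O)(C[C@@H](OC(=O)OC(C)(C)C)C/C(C)=C\COc1ccc2ccc(=O)oc2c1)C(=O)N1CCCC1
F6 | step 7 | (2S)-2-hydroxy-3-[(4R,6R)-4-{(1R)-1-iodo-2-[(2-oxo-2H-chromen-7-yl)oxy]ethyl}-4-methyl-2-oxo-1,3-dioxan-6-yl]-2-methyl-1-(pyrrolidin-1-yl)propan-1-one | O=C1O[C@H](C[C@](C)(O)C(=O)N2CCCC2)C[C@@](C)(O1)[C@H](I)COc1ccc2ccc(=O)oc2c1
F7 | step 8 | (2S,4S)-4-hydroxy-4-methyl-1-[(2R,3S)-2-methyl-3-{[(2-oxo-2H-chromen-7-yl)oxy]methyl}oxiran-2-yl]-5-oxo-5-(pyrrolidin-1-yl)pentan-2-yl 4-nitrobenzoate | C[C@](O)(C[C@H](OC(=O)c1ccc(cc1)[N+](=O)[O-])C[C@@]2(C)O[C@H]2COc2ccc3ccc(=O)oc3c2)C(=O)N1CCCC1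
F8 | step 8 | (2S,4S)-2,4-dihydroxy-2-methyl-5-[(2R,3S)-2-methyl-3-{[(2-oxo-2H-chromen-7-yl)oxy]methyl}oxiran-2-yl]-1-(pyrrolidin-1-yl)pentan-1-one | C[C@](O)(C[C@H](O)C[C@@]1(C)O[C@H]1COc1ccc2ccc(=O)oc2c1)C(=O)N1CCCC1
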